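**Retrosynthetic overview**

1. Core numbering used below: ring B is the cyclopentenone C1(=O)–C2–C3(OAc)–C3a=C7a; ring A is the cyclohexene C3a–C4–C5–C6–C7(Me2)–C7a; ring C is the 12-membered carbocycle running from C6 through CH2–CH2–C(=CH2)–CH2–CH(OAc)–CH=C(Me) to C2.
2. Feature: in ring C the acetoxy-bearing CH is allylic to the E-alkene and its ring CH2 neighbour sits on the exo-methylene carbon (a homoallylic alcohol on a 2-substituted allyl unit). The CH(O)–CH2 bond is cut to an enal on C2 and a 2-(bromomethyl)allyl arm on C6, joined last by a Nozaki–Hiyama allylation that closes ring C.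
3. Ring B: the C1–C7a bond comes from a Parham-type acylation of a ring A vinyl bromide onto a Weinreb amide. The C2–C3 bond and both ring B stereocentres come from an auxiliary-controlled anti-aldol between a β,γ-unsaturated imide (future enal as its PMB ether) and the ring A bromo-enal.
4. The C6 arm comes from a B-alkyl Suzuki coupling of a C6 vinyl group with silylated 2-bromoallyl alcohol. Ring A comes from 2-methylcyclohex-2-enone by asymmetric vinyl conjugate addition/methylation (C6 centre, C7 gem-dimethyl) and Vilsmeier bromoformylation.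
5. Ring order: A (purchased ring) → B → C; the bromide and the enal are unveiled just before ring C closure, and the new carbinol is acetylated last.

Key step: step 18

Remark: the sense of induction in steps 1 and 8 is assigned from the usual models (copper–phosphoramidite enantioface selection; chelated boron enolate reacting through an open transition state); ligand and oxazolidinone are available in both antipodes, so a reversed sense would be corrected without changing the route. Changes of the C6 descriptor between compounds reflect priority changes only.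

**Step 1**
Reactants: 1 2-methylcyclohex-2-en-1-one
Product: 4 (3S)-3-ethenyl-2,2-dimethylcyclohexan-1-one, via dimethylaluminium enolate 2 (not isolated), via lithium aluminate enolate 3 (not isolated)
Conditions: CH2=CHMgBr, Me2AlCl, Et2O, 0 °C; CuBr·SMe2 (5 mol %), BINOL-derived bis(1-phenylethyl)amine phosphoramidite (10 mol %), −30 °C; MeLi, THF, −30 °C; MeI, HMPA, → rt
Reagents that add atoms: vinylmagnesium bromide C=C[Mg]Br; iodomethane CI
Why: Copper-catalysed asymmetric conjugate addition of an alkenylalane to the α-substituted cyclic enone, in which the chiral copper complex delivers vinyl to one enantioface of C3 and so sets the (3S) centre (the future C6), followed by C-methylation of the regiodefined enolate, activated as its lithium ate complex, to give the quaternary gem-dimethyl carbon.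

**Step 2**
Reactants: 4 (3S)-3-ethenyl-2,2-dimethylcyclohexan-1-one
Product: 6 (4S)-2-bromo-4-ethenyl-3,3-dimethylcyclohex-1-ene-1-carbaldehyde, via bromovinyl iminium bromide 5 (not isolated)
Conditions: PBr3, DMF, CHCl3, 0 °C → 60 °C; aq. NaOAc
Reagents that add atoms: N,N-dimethylformamide CN(C)C=O; phosphorus tribromide BrP(Br)Br; water O
Why: Vilsmeier–Haack bromoformylation: the ketone can enolise only toward its CH2 side because the other α-carbon is quaternary, so formylation occurs there and the carbonyl oxygen is exchanged for bromide, while the stereocentre, β to the carbonyl, is untouched.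

**Step 3**
Reactants: 7 tert-butyl(but-3-yn-1-yloxy)dimethylsilane
Product: 10 (2E)-5-[(tert-butyldimethylsilyl)oxy]-3-methylpent-2-en-1-ol, via alkenylalane 8 (not isolated), via lithium alkenylaluminate 9 (not isolated)
Conditions: AlMe3, Cp2ZrCl2 (20 mol %), CH2Cl2, 0 °C → rt; n-BuLi, THF, −78 °C; (CH2O)n, −78 °C → rt
Reagents that add atoms: trimethylaluminium C[Al](C)C; formaldehyde (as paraformaldehyde) C=O
Why: Negishi zirconium-catalysed carboalumination adds methyl and aluminium syn across the terminal alkyne with methyl on the internal carbon, and the alkenyl aluminate is hydroxymethylated with retention, which fixes the E trisubstituted alkene.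

**Step 4**
Reactants: 10 (2E)-5-[(tert-butyldimethylsilyl)oxy]-3-methylpent-2-en-1-ol
Product: 11 tert-butyl{[(3E)-5-[(4-methoxybenzyl)oxy]-3-methylpent-3-en-1-yl]oxy}dimethylsilane
Conditions: NaH, PMBCl, n-Bu4NI (cat.), THF/DMF, 0 °C → rt
Reagents that add atoms: 4-methoxybenzyl chloride COc1ccc(CCl)cc1
Why: Williamson etherification of the primary allylic alkoxide; the silyl ether is inert to these conditions.

**Step 5**
Reactants: 11 tert-butyl{[(3E)-5-[(4-methoxybenzyl)oxy]-3-methylpent-3-en-1-yl]oxy}dimethylsilane
Product: 12 (3E)-5-[(4-methoxybenzyl)oxy]-3-methylpent-3-en-1-ol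
Conditions: n-Bu4NF, THF, 0 °C → rt
Reagents that add atoms: none
Why: Fluoride-induced desilylation cleaves the primary silyl ether and leaves the PMB ether.

**Step 6**
Reactants: 12 (3E)-5-[(4-methoxybenzyl)oxy]-3-methylpent-3-en-1-ol
Product: 13 (3E)-5-[(4-methoxybenzyl)oxy]-3-methylpent-3-enoic acid
Conditions: TEMPO (20 mol %), PhI(OAc)2 (2.5 equiv), MeCN/H2O 1:1, rt
Reagents that add atoms: water O
Why: TEMPO/PhI(OAc)2 oxidation takes the primary alcohol through the aldehyde hydrate to the acid under near-neutral conditions, which should keep the β,γ-alkene out of conjugation.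

**Step 7**
Reactants: 13 (3E)-5-[(4-methoxybenzyl)oxy]-3-methylpent-3-enoic acid; 14 (4R)-4-benzyl-1,3-oxazolidin-2-one
Product: 16 (4R)-4-benzyl-3-[(3E)-5-[(4-methoxybenzyl)oxy]-3-methylpent-3-enoyl]-1,3-oxazolidin-2-one, via mixed pivalic anhydride 15 (not isolated)
Conditions: t-BuCOCl, Et3N, THF, −20 °C; then 14, LiCl, −20 °C → rt
Reagents that add atoms: none
Why: N-Acylation of the oxazolidinone through the mixed anhydride with LiCl/Et3N activation avoids strong base and, at low temperature, limits migration of the β,γ-alkene.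

**Step 8**
Reactants: 16 (4R)-4-benzyl-3-[(3E)-5-[(4-methoxybenzyl)oxy]-3-methylpent-3-enoyl]-1,3-oxazolidin-2-one; 6 (4S)-2-bromo-4-ethenyl-3,3-dimethylcyclohex-1-ene-1-carbaldehyde
Product: 18 (4R)-4-benzyl-3-[(2S,3E)-2-{(R)-[(4S)-2-bromo-4-ethenyl-3,3-dimethylcyclohex-1-en-1-yl](hydroxy)methyl}-5-[(4-methoxybenzyl)oxy]-3-methylpent-3-enoyl]-1,3-oxazolidin-2-one, via dibutylboron enolate 17 (not isolated)
Conditions: 16, n-Bu2BOTf, i-Pr2NEt, CH2Cl2, 0 °C; added at −78 °C to 6 precomplexed with Et2AlCl (2 equiv), CH2Cl2; pH 7 buffer, MeOH, H2O2, 0 °C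
Reagents that add atoms: none
Why: Lewis-acid-mediated anti-aldol of an Evans boron enolate: the Z-enolate, with boron chelated to the oxazolidinone carbonyl, attacks the Et2AlCl-complexed aldehyde through an open transition state on the face away from the benzyl group (C2 becomes S) and the bulky aluminium-bound oxygen enforces the anti relationship (carbinol R), while the dienolate reacts at its α-carbon so the E-alkene stays β,γ.

**Step 9**
Reactants: 18 anti-aldol imide (as named in step 8)
Product: 19 (2S,3E)-2-{(R)-[(4S)-2-bromo-4-ethenyl-3,3-dimethylcyclohex-1-en-1-yl](hydroxy)methyl}-N-methoxy-5-[(4-methoxybenzyl)oxy]-N,3-dimethylpent-3-enamide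
Conditions: MeONHMe·HCl, AlMe3, THF, −20 °C → 0 °C
Reagents that add atoms: N,O-dimethylhydroxylamine hydrochloride CNOC.Cl
Why: Aluminium-amide transamination of the β-hydroxy imide, assisted by the free hydroxyl, gives the Weinreb amide and releases the auxiliary without touching either stereocentre.

**Step 10**
Reactants: 20 2-bromoprop-2-en-1-ol
Product: 21 [(2-bromoprop-2-en-1-yl)oxy](tert-butyl)dimethylsilane
Conditions: TBSCl, imidazole, CH2Cl2, 0 °C → rt
Reagents that add atoms: tert-butyldimethylsilyl chloride CC(C)(C)[Si](C)(C)Cl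
Why: Standard silylation of a primary allylic alcohol.

**Step 11**
Reactants: 19 Weinreb amide (as named in step 9); 21 [(2-bromoprop-2-en-1-yl)oxy](tert-butyl)dimethylsilane
Product: 23 (2S,3E)-2-{(R)-[(4R)-2-bromo-4-(3-{[(tert-butyldimethylsilyl)oxy]methyl}but-3-en-1-yl)-3,3-dimethylcyclohex-1-en-1-yl](hydroxy)methyl}-N-methoxy-5-[(4-methoxybenzyl)oxy]-N,3-dimethylpent-3-enamide, via alkylborane 22 (not isolated)
Conditions: 9-BBN (2.5 equiv), THF, 0 °C → rt; then 21, Pd(dppf)Cl2 (5 mol %), AsPh3 (10 mol %), Cs2CO3, DMF/H2O, rt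
Reagents that add atoms: none
Why: B-alkyl Suzuki–Miyaura coupling: 9-BBN hydroborates only the monosubstituted vinyl group (anti-Markovnikov; the amide and the trisubstituted alkenes are inert and the hydroxyl merely consumes excess borane), and zerovalent palladium inserts into the unhindered 1,1-disubstituted vinyl bromide of 21 far faster than into the tetrasubstituted ring bromide next to the quaternary carbon.

**Step 12**
Reactants: 23 arm-bearing Weinreb amide (as named in step 11)
Product: 26 (2S,3R,6R)-6-(3-{[(tert-butyldimethylsilyl)oxy]methyl}but-3-en-1-yl)-3-hydroxy-2-[(2E)-4-[(4-methoxybenzyl)oxy]but-2-en-2-yl]-7,7-dimethyl-2,3,4,5,6,7-hexahydro-1H-inden-1-one, via vinyllithium alkoxide 24 (not isolated), via chelated tetrahedral adduct 25 (not isolated)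
Conditions: t-BuLi (3.2 equiv), THF, −78 °C → −40 °C; aq. NH4Cl
Reagents that add atoms: none
Why: Parham-type cyclisation: after deprotonation of the hydroxyl, bromine–lithium exchange outruns addition of t-BuLi to the amide and the vinyllithium closes ring B (5-exo-trig) onto the Weinreb amide, whose chelated adduct survives until the quench, so the ketone never meets base and the cis C2/C3 relationship from the aldol is retained.

**Step 13**
Reactants: 26 hydroxy enone (as named in step 12)
Product: 27 (2S,3R,6R)-3-acetoxy-6-(3-{[(tert-butyldimethylsilyl)oxy]methyl}but-3-en-1-yl)-2-[(2E)-4-[(4-methoxybenzyl)oxy]but-2-en-2-yl]-7,7-dimethyl-2,3,4,5,6,7-hexahydro-1H-inden-1-one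
Conditions: Ac2O, pyridine, DMAP (cat.), CH2Cl2, 0 °C
Reagents that add atoms: acetic anhydride CC(=O)OC(C)=O
Why: DMAP-catalysed acetylation of the secondary allylic alcohol; β-elimination is not expected because it would generate a cyclopentadienone.

**Step 14**
Reactants: 27 acetoxy enone silyl ether (as named in step 13)
Product: 28 (2S,3R,6R)-3-acetoxy-6-[3-(hydroxymethyl)but-3-en-1-yl]-2-[(2E)-4-[(4-methoxybenzyl)oxy]but-2-en-2-yl]-7,7-dimethyl-2,3,4,5,6,7-hexahydro-1H-inden-1-one
Conditions: HF·pyridine, pyridine, THF, 0 °C → rt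
Reagents that add atoms: none
Why: Buffered HF desilylation removes the primary allylic silyl ether and leaves the acetate and the PMB ether.

**Step 15**
Reactants: 28 allylic alcohol (as named in step 14)
Product: 29 (2S,3R,6S)-3-acetoxy-6-[3-(bromomethyl)but-3-en-1-yl]-2-[(2E)-4-[(4-methoxybenzyl)oxy]but-2-en-2-yl]-7,7-dimethyl-2,3,4,5,6,7-hexahydro-1H-inden-1-one
Conditions: CBr4, PPh3, CH2Cl2, 0 °C
Reagents that add atoms: tetrabromomethane BrC(Br)(Br)Br
Why: Appel bromination of the primary allylic alcohol under neutral conditions; the two allyl termini are equivalent, so allylic transposition is immaterial.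

**Step 16**
Reactants: 29 allylic bromide PMB ether (as named in step 15)
Product: 30 (2S,3R,6S)-3-acetoxy-6-[3-(bromomethyl)but-3-en-1-yl]-2-[(2E)-4-hydroxybut-2-en-2-yl]-7,7-dimethyl-2,3,4,5,6,7-hexahydro-1H-inden-1-one
Conditions: DDQ, CH2Cl2/pH 7 buffer 10:1, 0 °C
Reagents that add atoms: none
Why: Oxidative PMB cleavage by DDQ (benzylic hydride abstraction, then hydrolysis) under buffered conditions that spare the allylic bromide, the acetate and the enone.

**Step 17**
Reactants: 30 allylic alcohol bromide (as named in step 16)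
Product: 31 (2S,3R,6S)-3-acetoxy-6-[3-(bromomethyl)but-3-en-1-yl]-7,7-dimethyl-2-[(2E)-4-oxobut-2-en-2-yl]-2,3,4,5,6,7-hexahydro-1H-inden-1-one
Conditions: MnO2 (activated, excess), CH2Cl2, rt
Reagents that add atoms: none
Why: MnO2 oxidation of the allylic alcohol gives the E-enal without base, so the now vinylogously activated C2–H is not disturbed; the enal is used at once.

**Step 18**
Reactants: 31 ring A/B acetoxy enone with bromide and enal arms (as named in step 17)
Product: 33 tricyclic homoallylic alcohol monoacetate with ring C closed and an (S)-carbinol next to the E-alkene, via allylchromium dichloride 32 (not isolated)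
Conditions: CrCl2 (10 equiv), THF, rt; 31 added by syringe pump over 10 h to 0.002 M
Reagents that add atoms: none
Why: CrCl2 reduces the allylic bromide in two one-electron steps to the allylchromium species 32 (trivalent chromium), which adds to the aldehyde through a closed six-membered chair transition state; the closest known reaction is the intramolecular Nozaki–Hiyama allylation used to close 12- to 14-membered carbocycles. Ring C closes in the 12-exo-trig mode by forming the bond between the carbinol carbon and the CH2 of the 2-substituted allyl unit. The new (S)-carbinol centre is set by the enal face that the tethered allyl terminus can reach: both arms leave the same face of the rigid ring A/B platform, and the chair with the chromium-bound oxygen on the outside of the forming ring is expected to be lowest in energy and to give the (S) configuration; this is the least secure element of the route. The step needs aldehyde chemoselectivity, which the weakly basic allylchromium secures over the hindered enone and the acetate, and no regiocontrol, because the two allyl termini are equivalent and transposition returns the same exo-methylene constitution. It also needs ring closure to outrun oligomerisation, which slow addition at high dilution and the cis disposition of the arms secure, and the neutral medium leaves the acidic C2–H and the β-acetoxy group intact.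

**Step 19**
Reactants: 33 tricyclic homoallylic alcohol monoacetate
Product: 34 CNP0121312.1, the diacetate
Conditions: Ac2O, pyridine, DMAP (cat.), CH2Cl2, 0 °C → rt
Reagents that add atoms: acetic anhydride CC(=O)OC(C)=O
Why: DMAP-catalysed acetylation of the unhindered ring C allylic alcohol with retention gives the target.

**Compound list**

1 | 2-methylcyclohex-2-en-1-one | CC1=CCCCC1=O | starting material
2 | dimethylaluminium enolate of the vinyl conjugate adduct | C=C[C@@H]1CCCC(O[Al](C)C)=C1C | intermediate (not isolated)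
3 | lithium trimethylaluminate enolate | [Li+].C=C[C@@H]1CCCC(O[Al-](C)(C)C)=C1C | intermediate (not isolated)
4 | (3S)-3-ethenyl-2,2-dimethylcyclohexan-1-one | C=C[C@@H]1CCCC(=O)C1(C)C | intermediate
5 | bromovinyl iminium bromide from 4 | C=C[C@@H]1CCC(C=[N+](C)C)=C(Br)C1(C)C.[Br-] | intermediate (not isolated)
6 | (4S)-2-bromo-4-ethenyl-3,3-dimethylcyclohex-1-ene-1-carbaldehyde | C=C[C@@H]1CCC(C=O)=C(Br)C1(C)C | intermediate
7 | tert-butyl(but-3-yn-1-yloxy)dimethylsilane | C#CCCO[Si](C)(C)C(C)(C)C | starting material
8 | (E)-[4-(tert-butyldimethylsilyloxy)-2-methylbut-1-en-1-yl]dimethylalane | C[Al](C)/C=C(\C)CCO[Si](C)(C)C(C)(C)C | intermediate (not isolated)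
9 | lithium butyl(dimethyl)alkenylaluminate from 8 | [Li+].CCCC[Al-](C)(C)/C=C(\C)CCO[Si](C)(C)C(C)(C)C | intermediate (not isolated)
10 | (2E)-5-[(tert-butyldimethylsilyl)oxy]-3-methylpent-2-en-1-ol | OC/C=C(\C)CCO[Si](C)(C)C(C)(C)C | intermediate
11 | tert-butyl{[(3E)-5-[(4-methoxybenzyl)oxy]-3-methylpent-3-en-1-yl]oxy}dimethylsilane | COc1ccc(COC/C=C(\C)CCO[Si](C)(C)C(C)(C)C)cc1 | intermediate
12 | (3E)-5-[(4-methoxybenzyl)oxy]-3-methylpent-3-en-1-ol | COc1ccc(COC/C=C(\C)CCO)cc1 | intermediate
13 | (3E)-5-[(4-methoxybenzyl)oxy]-3-methylpent-3-enoic acid | COc1ccc(COC/C=C(\C)CC(=O)O)cc1 | intermediate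
14 | (4R)-4-benzyl-1,3-oxazolidin-2-one | O=C1N[C@H](Cc2ccccc2)CO1 | starting material
15 | mixed anhydride of 13 with pivalic acid | COc1ccc(COC/C=C(\C)CC(=O)OC(=O)C(C)(C)C)cc1 | intermediate (not isolated)
16 | (4R)-4-benzyl-3-[(3E)-5-[(4-methoxybenzyl)oxy]-3-methylpent-3-enoyl]-1,3-oxazolidin-2-one | O=C(C/C(C)=C/COCc1ccc(OC)cc1)N1[C@H](Cc2ccccc2)COC1=O | intermediate
17 | (Z)-dibutylboron enolate of 16 | CCCCB(CCCC)O/C(=C\C(C)=C\COCc1ccc(OC)cc1)N1[C@H](Cc2ccccc2)COC1=O | intermediate (not isolated)
18 | anti-aldol imide, (2S) at the α-carbon, (R) at the carbinol, (4S) in ring A | O=C([C@@H](/C(C)=C/COCc1ccc(OC)cc1)[C@@H](O)C1=C(Br)C(C)(C)[C@H](C=C)CC1)N1[C@H](Cc2ccccc2)COC1=O | intermediate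
19 | Weinreb amide of the anti-aldol, (2S), carbinol (R), ring A (4S) | CON(C)C(=O)[C@@H](/C(C)=C/COCc1ccc(OC)cc1)[C@@H](O)C1=C(Br)C(C)(C)[C@H](C=C)CC1 | intermediate
20 | 2-bromoprop-2-en-1-ol | C=C(Br)CO | starting material
21 | [(2-bromoprop-2-en-1-yl)oxy](tert-butyl)dimethylsilane | C=C(Br)CO[Si](C)(C)C(C)(C)C | intermediate
22 | B-alkyl-9-borabicyclo[3.3.1]nonane from 19 | CON(C)C(=O)[C@@H](/C(C)=C/COCc1ccc(OC)cc1)[C@@H](O)C1=C(Br)C(C)(C)[C@H](CCB2C3CCCC2CCC3)CC1 | intermediate (not isolated)
23 | Weinreb amide carrying the 3-(silyloxymethyl)but-3-enyl arm, (2S), carbinol (R), ring A (4R) | CON(C)C(=O)[C@@H](/C(C)=C/COCc1ccc(OC)cc1)[C@@H](O)C1=C(Br)C(C)(C)[C@H](CCC(=C)CO[Si](C)(C)C(C)(C)C)CC1 | intermediate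
24 | vinyllithium lithium alkoxide from 23 | CON(C)C(=O)[C@@H](/C(C)=C/COCc1ccc(OC)cc1)[C@@H](O[Li])C1=C([Li])C(C)(C)[C@H](CCC(=C)CO[Si](C)(C)C(C)(C)C)CC1 | intermediate (not isolated)
25 | cyclic tetrahedral adduct (dilithium salt) | C=C(CO[Si](C)(C)C(C)(C)C)CC[C@@H]1CCC2=C(C(O[Li])(N(C)OC)[C@@H](/C(C)=C/COCc3ccc(OC)cc3)[C@H]2O[Li])C1(C)C | intermediate (not isolated)
26 | (2S,3R,6R)-3-hydroxy hexahydroinden-1-one with silyl ether arm and PMB ether side chain | C=C(CO[Si](C)(C)C(C)(C)C)CC[C@@H]1CCC2=C(C(=O)[C@@H](/C(C)=C/COCc3ccc(OC)cc3)[C@H]2O)C1(C)C | intermediate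
27 | (2S,3R,6R)-3-acetate of 26 | C=C(CO[Si](C)(C)C(C)(C)C)CC[C@@H]1CCC2=C(C(=O)[C@@H](/C(C)=C/COCc3ccc(OC)cc3)[C@H]2OC(C)=O)C1(C)C | intermediate
28 | (2S,3R,6R)-3-acetoxy enone with 3-(hydroxymethyl)but-3-enyl arm | C=C(CO)CC[C@@H]1CCC2=C(C(=O)[C@@H](/C(C)=C/COCc3ccc(OC)cc3)[C@H]2OC(C)=O)C1(C)C | intermediate
29 | (2S,3R,6S)-3-acetoxy enone with 3-(bromomethyl)but-3-enyl arm and PMB ether side chain | C=C(CBr)CC[C@@H]1CCC2=C(C(=O)[C@@H](/C(C)=C/COCc3ccc(OC)cc3)[C@H]2OC(C)=O)C1(C)C | intermediate
30 | (2S,3R,6S)-3-acetoxy enone with bromide arm and (2E)-4-hydroxybut-2-en-2-yl side chain | C=C(CBr)CC[C@@H]1CCC2=C(C(=O)[C@@H](/C(C)=C/CO)[C@H]2OC(C)=O)C1(C)C | intermediate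
31 | (2S,3R,6S)-3-acetoxy enone with bromide arm and (2E)-4-oxobut-2-en-2-yl side chain (key-step precursor) | C=C(CBr)CC[C@@H]1CCC2=C(C(=O)[C@@H](/C(C)=C/C=O)[C@H]2OC(C)=O)C1(C)C | intermediate
32 | allylchromium dichloride from 31 | C=C(C[Cr](Cl)Cl)CC[C@@H]1CCC2=C(C(=O)[C@@H](/C(C)=C/C=O)[C@H]2OC(C)=O)C1(C)C | intermediate (not isolated)
33 | tricyclic homoallylic alcohol monoacetate, ring C (S)-carbinol (key-step product) | C=C1CC[C@@H]2CCC3=C(C(=O)[C@@H](/C(C)=C/[C@@H](O)C1)[C@H]3OC(C)=O)C2(C)C | intermediate
34 | CNP0121312.1, the diacetate | C=C1CC[C@@H]2CCC3=C(C(=O)[C@@H](/C(C)=C/[C@@H](OC(C)=O)C1)[C@H]3OC(C)=O)C2(C)C | target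

**Totals**

Total step count: 19.
Longest linear sequence: 16 steps (steps 3–9 and 11–19, from compound 7).

**Steps most likely to fail**

Step 18. The facial selectivity at the aldehyde may be low or reversed, because it rests only on the conformation of the forming 12-membered ring. The fallback sets out from 31 and comes back to the route at 34. The cyclisation is run as described, the epimeric ring C (R)-carbinol F1 is separated from 33, and F1 is converted by Mitsunobu reaction with acetic acid (PPh3, DIAD, THF, 0 °C) with inversion directly into the diacetate 34; any 33 formed is acetylated as in step 19.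

Step 8. The anti selectivity may erode toward syn adducts through a competing closed transition state, or the complexed aldehyde may react sluggishly with the β,γ-unsaturated enolate. The fallback sets out from 13 (with 6) and comes back at 27; it takes the reliable syn-aldol and corrects C3 afterwards. Acid 13 is acylated onto (4S)-4-benzyl-1,3-oxazolidin-2-one as in step 7 to give the (4S)-imide F2. Its dibutylboron enolate (n-Bu2BOTf, i-Pr2NEt, no added Lewis acid) adds to 6 through the closed chair transition state to give the syn adduct F3, which has C2 as required and the epimeric carbinol. F3 is carried through the conditions of steps 9, 11 and 12 to the Weinreb amide F4, the arm-bearing amide F5 and the trans-hydroxy enone F6. Mitsunobu reaction of F6 with acetic acid (PPh3, DIAD) inverts C3 and delivers the cis-acetate 27 in the same operation.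

Step 1. The enantioselectivity of the vinyl transfer may be insufficient, or the aluminium enolate may resist clean C-methylation. The fallback sets out from 1 and comes back at 4; it replaces asymmetric catalysis by resolution. Copper-catalysed addition of vinylmagnesium bromide (CuI cat., TMSCl, THF, −78 °C) gives the racemic silyl enol ether F7; MeLi then MeI/HMPA gives the racemic ketone F8; the enantiomers are separated by preparative chromatography on a chiral stationary phase, and the (S)-enantiomer is 4.

**Further compounds**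

F1 | step 18 | ring C (R)-carbinol epimer of 33 | C=C1CC[C@@H]2CCC3=C(C(=O)[C@@H](/C(C)=C/[C@H](O)C1)[C@H]3OC(C)=O)C2(C)C
F2 | step 8 | (4S)-4-benzyl-3-[(3E)-5-[(4-methoxybenzyl)oxy]-3-methylpent-3-enoyl]-1,3-oxazolidin-2-one | O=C(C/C(C)=C/COCc1ccc(OC)cc1)N1[C@@H](Cc2ccccc2)COC1=O
F3 | step 8 | syn-aldol imide, (2S) at the α-carbon, (S) at the carbinol, (4S) in ring A | O=C([C@@H](/C(C)=C/COCc1ccc(OC)cc1)[C@H](O)C1=C(Br)C(C)(C)[C@H](C=C)CC1)N1[C@@H](Cc2ccccc2)COC1=O
F4 | step 8 | Weinreb amide of the syn-aldol | CON(C)C(=O)[C@@H](/C(C)=C/COCc1ccc(OC)cc1)[C@H](O)C1=C(Br)C(C)(C)[C@H](C=C)CC1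
F5 | step 8 | syn Weinreb amide carrying the 3-(silyloxymethyl)but-3-enyl arm | CON(C)C(=O)[C@@H](/C(C)=C/COCc1ccc(OC)cc1)[C@H](O)C1=C(Br)C(C)(C)[C@H](CCC(=C)CO[Si](C)(C)C(C)(C)C)CC1
F6 | step 8 | (2S,3S,6R)-trans-3-hydroxy hexahydroinden-1-one, C3 epimer of 26 | C=C(CO[Si](C)(C)C(C)(C)C)CC[C@@H]1CCC2=C(C(=O)[C@@H](/C(C)=C/COCc3ccc(OC)cc3)[C@@H]2O)C1(C)C
F7 | step 1 | racemic trimethylsilyl enol ether of 2-methyl-3-vinylcyclohexanone | C=CC1CCCC(O[Si](C)(C)C)=C1C
F8 | step 1 | racemic 3-ethenyl-2,2-dimethylcyclohexan-1-one | C=CC1CCCC(=O)C1(C)C
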